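**Retrosynthetic overview**
1. The 14-membered carbocycle is closed last by ring-closing metathesis at C6=C7; the 3,4-oxirane comes from a reagent-controlled Shi epoxidation (C–O) and the acetate from acylation of C13-OH.
2. Key step (C–O): a new amine-catalysed α-hydroxylation of a citronellal-type aldehyde makes the C13–O bond; this free hydroxyl then steers, by chelation, an indium-mediated allylation/lactonisation that sets C14 and C1 and closes the cis-lactone.
3. West aldehyde: from (R)-linalool (C8 from the chiral pool) by ozonolysis, Grignard addition to 4-methoxybut-3-en-2-one and organocatalytic transfer hydrogenation (C12).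
4. East bromide: from pent-1-en-4-yne by Negishi carboalumination/oxirane opening, oxidation, Morita–Baylis–Hillman reaction and SN2′ bromination.
5. Ring order: α-methylene-γ-lactone first (step 10), oxirane second (step 12), 14-membered ring last (step 13).

Numbering used for the target (cembrane numbering): C1 = ring-fusion CH bearing C15(=C17H2)–C16(=O); C14 = lactone O–CH; C13 = CH–OAc; C12 = CH–CH3; C8 = C(OH)CH3; C6=C7 = E-alkene; C3–C4 = oxirane. Target = (1S,3R,4R,8R,12S,13R,14R).
Assumption: pent-1-en-4-yne is bought (it is also one step from allyl bromide and ethynylmagnesium bromide).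

**Route**

Step 1
Reactants: 1 (R)-(−)-linalool
Product: 3 (4R)-4-methylhex-5-ene-1,4-diol, via hydroxy aldehyde 2 (not isolated)
Conditions: O3 (1.0 equiv, Sudan Red 7B end point), CH2Cl2/MeOH, −78 °C; then NaBH4, −78 °C → rt
Reagents that add atoms: ozone, [O-][O+]=O
Why: Chemoselective ozonolysis with reductive work-up, because the electron-rich trisubstituted alkene is cleaved much faster than the vinyl group; the C8 stereocentre from the chiral pool is untouched.

Step 2
Reactants: 3 (4R)-4-methylhex-5-ene-1,4-diol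
Product: 4 (3R)-6-chloro-3-methylhex-1-en-3-ol
Conditions: PPh3, N-chlorosuccinimide, CH2Cl2, −20 → 0 °C
Reagents that add atoms: N-chlorosuccinimide, O=C1CCC(=O)N1Cl
Why: Appel-type chlorination, in which the oxyphosphonium ion forms and is displaced (SN2) only at the unhindered primary carbinol.

Step 3
Reactants: 4 (3R)-6-chloro-3-methylhex-1-en-3-ol
Product: 5 {[(3R)-6-chloro-3-methylhex-1-en-3-yl]oxy}trimethylsilane
Conditions: 1-(trimethylsilyl)imidazole, CH2Cl2, rt
Reagents that add atoms: 1-(trimethylsilyl)imidazole, C[Si](C)(C)n1ccnc1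
Why: O-silylation masks the tertiary hydroxyl so that a Grignard reagent can be made from the chloride.

Step 4
Reactants: 5 {[(3R)-6-chloro-3-methylhex-1-en-3-yl]oxy}trimethylsilane; 6 (3E)-4-methoxybut-3-en-2-one
Product: 9 (2E,7R)-7-hydroxy-3,7-dimethylnona-2,8-dienal (E/Z mixture), via Grignard reagent 7 (not isolated), via tertiary carbinol 8 (not isolated)
Conditions: Mg turnings, THF, 50 °C; then 6, −40 → 0 °C; then 0.5 M aq. HCl, THF, 0 °C
Reagents that add atoms: water, O
Why: Grignard 1,2-addition to the vinylogous ester, then acid-induced allylic transposition/hydrolysis (loss of MeOH) gives the β-methyl enal while the same acid removes the silyl group; the E/Z ratio is irrelevant for step 5.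

Step 5
Reactants: 9 (2E,7R)-7-hydroxy-3,7-dimethylnona-2,8-dienal
Product: 10 (3S,7R)-7-hydroxy-3,7-dimethylnon-8-enal
Conditions: (S)-TRIP morpholinium salt (20 mol%), Hantzsch ester (1.1 equiv), dioxane, 50 °C
Reagents that add atoms: none
Why: Organocatalytic iminium transfer hydrogenation (asymmetric counteranion-directed catalysis), in which the chiral phosphate shields one face of the morpholinium iminium ion so that hydride sets C12 (3S in 10); E and Z iminium ions interconvert, so the mixture converges as in citral → citronellal, and the catalyst antipode is the mirror image of the one that gives (R)-citronellal.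

Step 6
Reactants: 11 pent-1-en-4-yne
Product: 14 (3E)-4-methylhepta-3,6-dien-1-ol, via alkenylalane 12 (not isolated), via aluminate 13 (not isolated)
Conditions: AlMe3 (2 equiv), Cp2ZrCl2 (25 mol%), ClCH2CH2Cl, rt; then nBuLi, hexane/THF, −78 °C; oxirane, −78 °C → rt; aq. HCl work-up
Reagents that add atoms: trimethylaluminium, C[Al](C)C; oxirane, C1CO1
Why: Negishi zirconium-catalysed carboalumination adds CH3 and Al syn across the alkyne only, which fixes the E-trisubstituted C3=C4 alkene, and the ate complex opens oxirane with retention of geometry.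

Step 7
Reactants: 14 (3E)-4-methylhepta-3,6-dien-1-ol
Product: 15 (3E)-4-methylhepta-3,6-dienal
Conditions: Dess–Martin periodinane, CH2Cl2, 0 °C; used at once
Reagents that add atoms: none
Why: Dess–Martin oxidation is neutral and fast, so the β,γ-unsaturated aldehyde is not isomerised into conjugation.

Step 8
Reactants: 15 (3E)-4-methylhepta-3,6-dienal; 16 methyl acrylate
Product: 17 methyl (5E)-3-hydroxy-6-methyl-2-methylidenenona-5,8-dienoate (racemic)
Conditions: DABCO (0.5 equiv), 16 (3 equiv), MeOH, rt, 2–3 d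
Reagents that add atoms: none
Why: Morita–Baylis–Hillman reaction; the new carbinol centre is racemic and is erased in step 9.

Step 9
Reactants: 17 methyl (5E)-3-hydroxy-6-methyl-2-methylidenenona-5,8-dienoate
Product: 18 methyl (2Z,5E)-2-(bromomethyl)-6-methylnona-2,5,8-trienoate
Conditions: PBr3 (0.4 equiv), Et2O, −10 → 0 °C
Reagents that add atoms: phosphorus tribromide, BrP(Br)Br
Why: SN2′ bromination with allylic transposition gives the conjugated, thermodynamically preferred (Z)-2-(bromomethyl)alk-2-enoate.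

Step 10
Reactants: 10 (3S,7R)-7-hydroxy-3,7-dimethylnon-8-enal; 18 methyl (2Z,5E)-2-(bromomethyl)-6-methylnona-2,5,8-trienoate
Product: 23 (4S,5R)-5-[(1R,2S,6R)-1,6-dihydroxy-2,6-dimethyloct-7-en-1-yl]-3-methylidene-4-[(2E)-3-methylhexa-2,5-dien-1-yl]oxolan-2-one, via silyloxy aldehyde 19 (not isolated), via hydroxy aldehyde 20 (not isolated), via allylindium reagent 21 (not isolated), via hydroxy ester 22 (not isolated)
Conditions: L-proline (30 mol%), Me3SiOOSiMe3 (1.3 equiv), CHCl3, 0 °C; then 18 (1.3 equiv), In powder (1.5 equiv), THF/sat. aq. NH4Cl, rt; then PPTS (cat.), CH2Cl2, rt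
Reagents that add atoms: bis(trimethylsilyl) peroxide, C[Si](C)(C)OO[Si](C)(C)C
Why: Proposed new method: L-proline-catalysed enamine α-hydroxylation of an aldehyde with bis(trimethylsilyl) peroxide as electrophilic oxygen source, in which the E-enamine of 10 attacks the O–O bond of the peroxide hydrogen-bonded to the proline CO2H (closed transition state as in proline α-aminoxylation), so the C13–O bond forms on the acid-bearing face (13R, catalyst control) and Me3SiO− leaves; the closest known reaction types are proline-catalysed α-aminoxylation with nitrosobenzene, amine-catalysed α-benzoyloxylation with dibenzoyl peroxide and enolate hydroxylation with the same peroxide; the α-silyloxy aldehyde hydrolyses in the aqueous medium and its free OH chelates indium in a known Barbier allylation with the Z-bromide (Cram-chelate attack gives 14R syn to 13-OH, the cyclic transition state of the Z-2-(methoxycarbonyl)allylindium gives the syn adduct and hence 1S), after which lactonisation closes the cis-fused α-methylene-γ-butyrolactone.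

Step 11
Reactants: 23 (lactone diol)
Product: 24 (1R,2S,6R)-6-hydroxy-2,6-dimethyl-1-{(2R,3S)-4-methylidene-3-[(2E)-3-methylhexa-2,5-dien-1-yl]-5-oxooxolan-2-yl}oct-7-en-1-yl acetate
Conditions: Ac2O (1.3 equiv), pyridine, DMAP (5 mol%), CH2Cl2, 0 °C
Reagents that add atoms: acetic anhydride, CC(=O)OC(C)=O
Why: Nucleophile-catalysed acylation acetylates only the secondary C13 hydroxyl, because the tertiary allylic C8 hydroxyl is too hindered.

Step 12
Reactants: 24 (acetate)
Product: 25 (1R,2S,6R)-6-hydroxy-2,6-dimethyl-1-[(2R,3S)-4-methylidene-3-{[(2R,3R)-3-methyl-3-(prop-2-en-1-yl)oxiran-2-yl]methyl}-5-oxooxolan-2-yl]oct-7-en-1-yl acetate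
Conditions: Shi ketone from D-fructose (30 mol%), KHSO5 (1.5 equiv), K2CO3, Bu4NHSO4, MeCN/CH2(OMe)2/aq. buffer pH 9.3, 0 °C
Reagents that add atoms: potassium peroxymonosulfate, [K+].[O-]S(=O)(=O)OO
Why: Shi asymmetric epoxidation, in which the chiral dioxirane attacks the only electron-rich trisubstituted alkene through the spiro transition state and, as for other E-trisubstituted alkenes, the D-fructose-derived ketone gives the (3R,4R)-oxirane under reagent control; the terminal alkenes and the acrylate react much more slowly.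

Step 13
Reactants: 25 (epoxy acetate)
Product: 26 (1S,3R,4R,8R,12S,13R,14R)-13-acetoxy-3,4-epoxy-8-hydroxycembra-6E,15(17)-dien-16,14-olide (CNP0202356.3)
Conditions: second-generation Grubbs catalyst RuCl2(=CHPh)(H2IMes)(PCy3) (10 mol%), 1,4-benzoquinone (20 mol%), CH2Cl2 (1 mM), 40 °C
Reagents that add atoms: none
Why: Ring-closing metathesis between the allyl group and the vinyl carbinol closes the 14-membered ring with loss of ethene; the quaternary allylic C8 makes the E-alkene strongly preferred, and a 7-membered ring through the acrylate is excluded because it would contain a trans-fused oxirane.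

**Compound list**
1 | (R)-(−)-linalool, (3R)-3,7-dimethylocta-1,6-dien-3-ol | CC(C)=CCC[C@@](C)(O)C=C | starting material
2 | (4R)-4-hydroxy-4-methylhex-5-enal (ozonolysis product, in equilibrium with its lactol) | O=CCC[C@@](C)(O)C=C | intermediate
3 | (4R)-4-methylhex-5-ene-1,4-diol | OCCC[C@@](C)(O)C=C | intermediate
4 | (3R)-6-chloro-3-methylhex-1-en-3-ol | ClCCC[C@@](C)(O)C=C | intermediate
5 | {[(3R)-6-chloro-3-methylhex-1-en-3-yl]oxy}trimethylsilane | ClCCC[C@@](C)(O[Si](C)(C)C)C=C | intermediate
6 | (3E)-4-methoxybut-3-en-2-one | CO/C=C/C(C)=O | starting material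
7 | {(4R)-4-methyl-4-[(trimethylsilyl)oxy]hex-5-en-1-yl}magnesium chloride | Cl[Mg]CCC[C@@](C)(O[Si](C)(C)C)C=C | intermediate
8 | (1E,7R)-1-methoxy-3,7-dimethyl-7-[(trimethylsilyl)oxy]nona-1,8-dien-3-ol (both C3 epimers, formed as magnesium alkoxide) | CO/C=C/C(C)(O)CCC[C@@](C)(O[Si](C)(C)C)C=C | intermediate
9 | (2E,7R)-7-hydroxy-3,7-dimethylnona-2,8-dienal (E drawn; contains 2Z isomer) | O=C/C=C(\C)CCC[C@@](C)(O)C=C | intermediate
10 | (3S,7R)-7-hydroxy-3,7-dimethylnon-8-enal | O=CC[C@@H](C)CCC[C@@](C)(O)C=C | intermediate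
11 | pent-1-en-4-yne | C=CCC#C | starting material
12 | dimethyl[(1E)-2-methylpenta-1,4-dien-1-yl]alumane | C[Al](C)/C=C(\C)CC=C | intermediate
13 | lithium butyldimethyl[(1E)-2-methylpenta-1,4-dien-1-yl]aluminate | [Li+].CCCC[Al-](C)(C)/C=C(\C)CC=C | intermediate
14 | (3E)-4-methylhepta-3,6-dien-1-ol | OCC/C=C(\C)CC=C | intermediate
15 | (3E)-4-methylhepta-3,6-dienal | O=CC/C=C(\C)CC=C | intermediate
16 | methyl acrylate | C=CC(=O)OC | starting material
17 | methyl (5E)-3-hydroxy-6-methyl-2-methylidenenona-5,8-dienoate (racemic) | C=C(C(=O)OC)C(O)C/C=C(\C)CC=C | intermediate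
18 | methyl (2Z,5E)-2-(bromomethyl)-6-methylnona-2,5,8-trienoate | BrC/C(C(=O)OC)=C\C/C=C(\C)CC=C | intermediate
19 | (2R,3S,7R)-7-hydroxy-3,7-dimethyl-2-[(trimethylsilyl)oxy]non-8-enal | O=C[C@H](O[Si](C)(C)C)[C@@H](C)CCC[C@@](C)(O)C=C | intermediate
20 | (2R,3S,7R)-2,7-dihydroxy-3,7-dimethylnon-8-enal | O=C[C@H](O)[C@@H](C)CCC[C@@](C)(O)C=C | intermediate
21 | dibromo[(2Z,5E)-2-(methoxycarbonyl)-6-methylnona-2,5,8-trien-1-yl]indium (allylindium reagent, drawn as monomeric dibromide) | Br[In](Br)C/C(C(=O)OC)=C\C/C=C(\C)CC=C | intermediate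
22 | methyl (3S,4R,5R,6S,10R)-4,5,10-trihydroxy-6,10-dimethyl-2-methylidene-3-[(2E)-3-methylhexa-2,5-dien-1-yl]dodec-11-enoate | COC(=O)C(=C)[C@H](C/C=C(\C)CC=C)[C@@H](O)[C@H](O)[C@@H](C)CCC[C@@](C)(O)C=C | intermediate
23 | (4S,5R)-5-[(1R,2S,6R)-1,6-dihydroxy-2,6-dimethyloct-7-en-1-yl]-3-methylidene-4-[(2E)-3-methylhexa-2,5-dien-1-yl]oxolan-2-one | C=C1C(=O)O[C@@H]([C@H](O)[C@@H](C)CCC[C@@](C)(O)C=C)[C@H]1C/C=C(\C)CC=C | intermediate
24 | (1R,2S,6R)-6-hydroxy-2,6-dimethyl-1-{(2R,3S)-4-methylidene-3-[(2E)-3-methylhexa-2,5-dien-1-yl]-5-oxooxolan-2-yl}oct-7-en-1-yl acetate | C=C1C(=O)O[C@@H]([C@H](OC(C)=O)[C@@H](C)CCC[C@@](C)(O)C=C)[C@H]1C/C=C(\C)CC=C | intermediate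
25 | (1R,2S,6R)-6-hydroxy-2,6-dimethyl-1-[(2R,3S)-4-methylidene-3-{[(2R,3R)-3-methyl-3-(prop-2-en-1-yl)oxiran-2-yl]methyl}-5-oxooxolan-2-yl]oct-7-en-1-yl acetate | C=C1C(=O)O[C@@H]([C@H](OC(C)=O)[C@@H](C)CCC[C@@](C)(O)C=C)[C@H]1C[C@H]2O[C@]2(C)CC=C | intermediate
26 | (1S,3R,4R,8R,12S,13R,14R)-13-acetoxy-3,4-epoxy-8-hydroxycembra-6E,15(17)-dien-16,14-olide (CNP0202356.3) | C=C1C(=O)O[C@H]2[C@H](OC(C)=O)[C@@H](C)CCC[C@@](C)(O)/C=C/C[C@@]3(C)O[C@@H]3C[C@@H]12 | target

**Step count and risks**
Total step count: 13. Longest linear sequence: 9 steps (steps 1–5 and 10–13, from (R)-linalool); the east bromide takes 4 steps (6–9).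

Steps most likely to fail:

Step 10 (the proposed new α-hydroxylation). The silyl peroxide may transfer oxygen too slowly to the enamine or oxidise the amine catalyst, and the α-hydroxy aldehyde can dimerise or epimerise before it is trapped. The fallback uses known chemistry and sets out from 10. L-Proline-catalysed α-aminoxylation with nitrosobenzene (CHCl3, 4 °C), followed by NaBH4 in the same pot, gives (2R,3S,7R)-2-(anilinooxy)-3,7-dimethylnon-8-ene-1,7-diol F1. Zn dust in AcOH (or CuSO4 in MeOH) cleaves the N–O bond to (2R,3S,7R)-3,7-dimethylnon-8-ene-1,2,7-triol F2. TEMPO/N-chlorosuccinimide (Bu4NCl, CH2Cl2/aq. NaHCO3–K2CO3) oxidises only the primary hydroxyl. The fallback comes back to the route at hydroxy aldehyde 20, which is taken through the indium stage of step 10 to 23.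

Step 13 (ring-closing metathesis). Closure at the hindered vinyl carbinol may be slow, and oligomers or E/Z mixtures are possible. The fallback closes the ring at C1–C14 instead and sets out from 20 and 18. Cross-metathesis (second-generation Hoveyda–Grubbs catalyst RuCl2(=CH-2-iPrOC6H4)(H2IMes), CH2Cl2, 40 °C) joins the vinyl carbinol of 20 to the allyl end of 18 and gives methyl (2Z,5E,8E,10R,14S,15R)-2-(bromomethyl)-10,15-dihydroxy-6,10,14-trimethyl-16-oxohexadeca-2,5,8-trienoate F3. Intramolecular Barbier allylation (In powder, THF/aq. NH4Cl, high dilution) gives the macrocyclic hydroxy ester methyl 2-[(1S,2R,3R,4S,8R,9E,12E)-2,3,8-trihydroxy-4,8,12-trimethylcyclotetradeca-9,12-dien-1-yl]prop-2-enoate F4. PPTS lactonises it to (1S,8R,12S,13R,14R)-8,13-dihydroxycembra-3E,6E,15(17)-trien-16,14-olide F5. Ac2O/pyridine gives (1S,8R,12S,13R,14R)-13-acetoxy-8-hydroxycembra-3E,6E,15(17)-trien-16,14-olide F6, and Shi epoxidation as in step 12 comes back to the route at 26.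

Step 8 (Morita–Baylis–Hillman reaction). The reaction is slow with aliphatic aldehydes, and the amine can isomerise the β,γ-unsaturated aldehyde 15 into conjugation. The fallback sets out from 15 and replaces the amine-catalysed process by vinylalumination. Methyl propiolate with iBu2AlH and N-methylmorpholine N-oxide (THF, 0 °C) gives methyl 2-[bis(2-methylpropyl)alumanyl]prop-2-enoate F7, which adds to 15 at low temperature without base; the fallback comes back to the route at 17.

**Further compounds**
F1 | step 10 | (2R,3S,7R)-2-(anilinooxy)-3,7-dimethylnon-8-ene-1,7-diol | OC[C@H](ONc1ccccc1)[C@@H](C)CCC[C@@](C)(O)C=C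
F2 | step 10 | (2R,3S,7R)-3,7-dimethylnon-8-ene-1,2,7-triol | OC[C@H](O)[C@@H](C)CCC[C@@](C)(O)C=C
F3 | step 13 | methyl (2Z,5E,8E,10R,14S,15R)-2-(bromomethyl)-10,15-dihydroxy-6,10,14-trimethyl-16-oxohexadeca-2,5,8-trienoate | O=C[C@H](O)[C@@H](C)CCC[C@@](C)(O)/C=C/C/C(C)=C/C/C=C(\CBr)C(=O)OC
F4 | step 13 | methyl 2-[(1S,2R,3R,4S,8R,9E,12E)-2,3,8-trihydroxy-4,8,12-trimethylcyclotetradeca-9,12-dien-1-yl]prop-2-enoate | COC(=O)C(=C)[C@@H]1C/C=C(\C)C/C=C/[C@](C)(O)CCC[C@H](C)[C@@H](O)[C@@H]1O
F5 | step 13 | (1S,8R,12S,13R,14R)-8,13-dihydroxycembra-3E,6E,15(17)-trien-16,14-olide | C=C1C(=O)O[C@H]2[C@H](O)[C@@H](C)CCC[C@@](C)(O)/C=C/C/C(C)=C/C[C@@H]12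
F6 | step 13 | (1S,8R,12S,13R,14R)-13-acetoxy-8-hydroxycembra-3E,6E,15(17)-trien-16,14-olide | C=C1C(=O)O[C@H]2[C@H](OC(C)=O)[C@@H](C)CCC[C@@](C)(O)/C=C/C/C(C)=C/C[C@@H]12
F7 | step 8 | methyl 2-[bis(2-methylpropyl)alumanyl]prop-2-enoate | C=C(C(=O)OC)[Al](CC(C)C)CC(C)C
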